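**Retrosynthetic overview**
- The ketone comes last: oxidation of a homoallylic alcohol made by α‑selective addition of an (E)‑allylbarium reagent (furan side chain, from 3‑(chloromethyl)furan and isoprene monoxide) to an oxolane–lactone acetaldehyde.
- The γ‑lactone is formed by Baeyer–Villiger ring expansion of a 2‑methyl‑2‑(oxolan‑2‑yl)cyclobutanone (four‑ to five‑membered ring, retention at the migrating carbon).
- The cyclobutanone and the oxolane arise together from an (E)‑1‑alkenylcyclopropanol carrying the tertiary alcohol, by oxidative etherification with semipinacol ring expansion (three‑ to four‑membered ring); this is the key step.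
- The alkenylcyclopropanol comes from a Kulinkovich reaction on an (E)‑2‑methyl enoate (cross‑metathesis with methyl methacrylate); the tertiary carbinol comes from Sharpless epoxidation and reductive opening of an allylic alcohol made by carboalumination of hex‑1‑en‑5‑yne.
- Ring order: cyclopropane, then oxolane and cyclobutanone together, then γ‑lactone; the furan is bought.

Assumption: the SMILES is read as R at both oxolane stereocentres, S at the lactone quaternary carbon and E at the olefin, and this enantiomer is the one made.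

**Step 1**
Reactants: 1 hex‑1‑en‑5‑yne
Product: 4 (2E)‑3‑methylhepta‑2,6‑dien‑1‑ol, via alkenyldimethylalane 2 (not isolated), via lithium alkenylaluminate 3 (not isolated)
Conditions: Me3Al (2 equiv), Cp2ZrCl2 (20 mol%), CH2Cl2, 0 °C to rt; volatiles removed; n‑BuLi, THF/hexane, −78 °C; (CH2O)n, −78 °C to rt; aq HCl
Reagents that add atoms: trimethylaluminium C[Al](C)C; formaldehyde (as paraformaldehyde) C=O
Why: Negishi zirconium‑catalysed carboalumination adds methyl and aluminium syn across the terminal alkyne (the isolated terminal alkene reacts far more slowly), and the derived aluminate is hydroxymethylated with retention, which fixes the E trisubstituted olefin.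

**Step 2**
Reactants: 4 (2E)‑3‑methylhepta‑2,6‑dien‑1‑ol
Product: 5 [(2R,3R)‑3‑(but‑3‑en‑1‑yl)‑3‑methyloxiran‑2‑yl]methanol
Conditions: Ti(OiPr)4 (5 mol%), D‑(−)‑diethyl tartrate (6 mol%), t‑BuOOH, 4 Å molecular sieves, CH2Cl2, −20 °C
Reagents that add atoms: tert‑butyl hydroperoxide CC(C)(C)OO
Why: Sharpless asymmetric epoxidation touches only the allylic alcohol, and D‑(−)‑tartrate gives the (2R,3R)‑epoxide (mirror image of the geraniol/L‑(+)‑tartrate outcome), which sets the future quaternary oxolane carbon.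

**Step 3**
Reactants: 5 [(2R,3R)‑3‑(but‑3‑en‑1‑yl)‑3‑methyloxiran‑2‑yl]methanol
Product: 6 (3R)‑3‑methylhept‑6‑ene‑1,3‑diol
Conditions: NaAlH2(OCH2CH2OMe)2, THF, 0 °C; aq NaOH
Reagents that add atoms: none
Why: Reductive opening of a 2,3‑epoxy alcohol by alkoxide‑bound aluminium hydride delivers hydride to C‑2, so the C‑3–O bond and its configuration are kept and the 1,3‑diol results.

**Step 4**
Reactants: 6 (3R)‑3‑methylhept‑6‑ene‑1,3‑diol; 7 methyl methacrylate
Product: 8 methyl (2E,6R)‑6,8‑dihydroxy‑2,6‑dimethyloct‑2‑enoate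
Conditions: second‑generation Grubbs catalyst (5 mol%), 7 (6 equiv), CH2Cl2, 40 °C
Reagents that add atoms: none
Why: Olefin cross‑metathesis of a terminal alkene with the non‑dimerising methacrylate is selective for the cross product and gives the E enoate (typically >20:1) with free hydroxyls tolerated.

**Step 5**
Reactants: 8 methyl (2E,6R)‑6,8‑dihydroxy‑2,6‑dimethyloct‑2‑enoate
Product: 9 (3R,6E)‑7‑(1‑hydroxycyclopropyl)‑3‑methyloct‑6‑ene‑1,3‑diol
Conditions: EtMgBr (6 equiv, slow addition), Ti(OiPr)4 (50 mol%), THF, 0 °C to rt; aq NH4Cl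
Reagents that add atoms: ethylmagnesium bromide CC[Mg]Br
Why: Kulinkovich cyclopropanation: the titanacyclopropane from EtMgBr and Ti(OiPr)4 adds twice to the ester carbonyl (α‑substituted enoates are accepted), the olefin geometry is untouched, and the extra Grignard reagent only deprotonates the two hydroxyls.

**Step 6**
Reactants: 9 (3R,6E)‑7‑(1‑hydroxycyclopropyl)‑3‑methyloct‑6‑ene‑1,3‑diol
Product: 11 (5S)‑5‑[(2R,5R)‑5‑(2‑hydroxyethyl)‑5‑methyloxolan‑2‑yl]‑5‑methyloxolan‑2‑one, via cyclobutanone 10 (not isolated)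
Conditions: C2‑symmetric ArI(OAc)2 [Ar = 2,6‑bis(1‑methoxy‑1‑oxopropan‑2‑yloxy)phenyl; hand not drawn: CC(=O)OI(OC(C)=O)c1c(OC(C)C(=O)OC)cccc1OC(C)C(=O)OC] (1.3 equiv, the enantiomer that gives 10), (CF3)2CHOH/CH2Cl2 1:4, −40 to 0 °C; then mCPBA (1.5 equiv), 0 °C to rt
Reagents that add atoms: 3‑chloroperbenzoic acid OOC(=O)c1cccc(Cl)c1
Why: Proposed new method: the chiral aryl‑λ3‑iodane (trivalent iodine) activates one face of the electron‑rich trisubstituted olefin, a cyclopropanol C–C bond migrates anti to iodine onto the tertiary carbon (semipinacol ring expansion, sets the quaternary centre), and the tertiary hydroxyl displaces the aryliodanyl group at the neighbouring carbon with inversion (5‑exo‑tet, sets the oxolane CH centre), a net syn oxy‑alkylation of the E olefin whose facial sense is fixed by the lactate ligands so that, with the pre‑set R carbinol, the 2,5‑trans oxolane results; the closest known reaction types are lactate‑iodane‑mediated enantioselective oxidative 1,2‑shifts of alkenes and halonium‑triggered semipinacol ring expansions of alkenylcyclopropanols, and the Baeyer–Villiger oxidation in the same flask moves the quaternary carbon onto oxygen with retention.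

**Step 7**
Reactants: 11 (5S)‑5‑[(2R,5R)‑5‑(2‑hydroxyethyl)‑5‑methyloxolan‑2‑yl]‑5‑methyloxolan‑2‑one
Product: 12 2‑[(2R,5R)‑2‑methyl‑5‑[(2S)‑2‑methyl‑5‑oxooxolan‑2‑yl]oxolan‑2‑yl]acetaldehyde
Conditions: Dess–Martin periodinane, CH2Cl2, 0 °C to rt
Reagents that add atoms: none
Why: Dess–Martin oxidation takes the primary alcohol to the aldehyde under near‑neutral conditions that leave the lactone and the β‑alkoxy aldehyde intact.

**Step 8**
Reactants: 13 3‑(chloromethyl)furan; 14 2‑methyl‑2‑vinyloxirane (racemic)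
Product: 16 (2E)‑5‑(furan‑3‑yl)‑2‑methylpent‑2‑en‑1‑ol, via Grignard reagent 15 (not isolated)
Conditions: Mg, THF, 0 °C; then CuI (10 mol%), 14, −30 °C; aq NH4Cl
Reagents that add atoms: none
Why: Copper‑catalysed SN2' opening of a vinyl oxirane by a Grignard reagent gives the 2‑methylallylic alcohol mainly as the E isomer (about 9:1 expected), the minor Z isomer being removed on AgNO3‑impregnated silica.

**Step 9**
Reactants: 16 (2E)‑5‑(furan‑3‑yl)‑2‑methylpent‑2‑en‑1‑ol
Product: 17 3‑[(3E)‑5‑chloro‑4‑methylpent‑3‑en‑1‑yl]furan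
Conditions: NCS, Me2S, CH2Cl2, −20 to 0 °C
Reagents that add atoms: N‑chlorosuccinimide O=C1CCC(=O)N1Cl
Why: Corey–Kim chlorination activates the primary allylic alcohol as an alkoxysulfonium salt that chloride displaces by SN2, without allylic transposition or loss of olefin geometry.

**Step 10**
Reactants: 17 3‑[(3E)‑5‑chloro‑4‑methylpent‑3‑en‑1‑yl]furan; 12 2‑[(2R,5R)‑2‑methyl‑5‑[(2S)‑2‑methyl‑5‑oxooxolan‑2‑yl]oxolan‑2‑yl]acetaldehyde
Product: 19 (5S)‑5‑[(2R,5R)‑5‑[(4E)‑7‑(furan‑3‑yl)‑2‑hydroxy‑4‑methylhept‑4‑en‑1‑yl]‑5‑methyloxolan‑2‑yl]‑5‑methyloxolan‑2‑one (both carbinol epimers), via allylbarium chloride 18 (not isolated)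
Conditions: BaI2, Li, biphenyl, THF, rt (activated Ba); 17, −78 °C; then 12, −78 °C; aq NH4Cl
Reagents that add atoms: none
Why: Yamamoto‑type allylbarium addition attacks the aldehyde through the α‑carbon with retention of the E olefin and much faster than the lactone at −78 °C; the new carbinol centre is formed unselectively and is erased in step 11.

**Step 11**
Reactants: 19 (5S)‑5‑[(2R,5R)‑5‑[(4E)‑7‑(furan‑3‑yl)‑2‑hydroxy‑4‑methylhept‑4‑en‑1‑yl]‑5‑methyloxolan‑2‑yl]‑5‑methyloxolan‑2‑one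
Product: 20 (5S)‑5‑[(2R,5R)‑5‑[(4E)‑7‑(furan‑3‑yl)‑4‑methyl‑2‑oxohept‑4‑en‑1‑yl]‑5‑methyloxolan‑2‑yl]‑5‑methyloxolan‑2‑one (CNP0156092.1)
Conditions: Dess–Martin periodinane, pyridine, CH2Cl2, 0 °C
Reagents that add atoms: none
Why: Buffered Dess–Martin oxidation gives the β,γ‑unsaturated ketone without moving the olefin into conjugation, opening the β‑alkoxy ketone or touching the furan.

**Compound list**
1 | hex‑1‑en‑5‑yne | C#CCCC=C | starting material
2 | dimethyl[(1E)‑2‑methylhexa‑1,5‑dien‑1‑yl]alumane | C=CCC/C(C)=C/[Al](C)C | intermediate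
3 | lithium butyl(dimethyl)[(1E)‑2‑methylhexa‑1,5‑dien‑1‑yl]aluminate | [Li+].C=CCC/C(C)=C/[Al-](C)(C)CCCC | intermediate
4 | (2E)‑3‑methylhepta‑2,6‑dien‑1‑ol | C=CCC/C(C)=C/CO | intermediate
5 | [(2R,3R)‑3‑(but‑3‑en‑1‑yl)‑3‑methyloxiran‑2‑yl]methanol | OC[C@H]1O[C@]1(C)CCC=C | intermediate
6 | (3R)‑3‑methylhept‑6‑ene‑1,3‑diol | OCC[C@](C)(O)CCC=C | intermediate
7 | methyl methacrylate | C=C(C)C(=O)OC | starting material
8 | methyl (2E,6R)‑6,8‑dihydroxy‑2,6‑dimethyloct‑2‑enoate | COC(=O)/C(C)=C/CC[C@@](C)(O)CCO | intermediate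
9 | (3R,6E)‑7‑(1‑hydroxycyclopropyl)‑3‑methyloct‑6‑ene‑1,3‑diol | OCC[C@](C)(O)CC/C=C(\C)C1(O)CC1 | intermediate
10 | (2S)‑2‑[(2R,5R)‑5‑(2‑hydroxyethyl)‑5‑methyloxolan‑2‑yl]‑2‑methylcyclobutan‑1‑one | OCC[C@@]1(C)CC[C@H]([C@]2(C)CCC2=O)O1 | intermediate
11 | (5S)‑5‑[(2R,5R)‑5‑(2‑hydroxyethyl)‑5‑methyloxolan‑2‑yl]‑5‑methyloxolan‑2‑one | OCC[C@@]1(C)CC[C@H]([C@]2(C)CCC(=O)O2)O1 | intermediate
12 | 2‑[(2R,5R)‑2‑methyl‑5‑[(2S)‑2‑methyl‑5‑oxooxolan‑2‑yl]oxolan‑2‑yl]acetaldehyde | O=CC[C@@]1(C)CC[C@H]([C@]2(C)CCC(=O)O2)O1 | intermediate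
13 | 3‑(chloromethyl)furan | ClCc1ccoc1 | starting material
14 | 2‑methyl‑2‑vinyloxirane (racemic) | C=CC1(C)CO1 | starting material
15 | (furan‑3‑ylmethyl)magnesium chloride | Cl[Mg]Cc1ccoc1 | intermediate
16 | (2E)‑5‑(furan‑3‑yl)‑2‑methylpent‑2‑en‑1‑ol | OC/C(C)=C/CCc1ccoc1 | intermediate
17 | 3‑[(3E)‑5‑chloro‑4‑methylpent‑3‑en‑1‑yl]furan | ClC/C(C)=C/CCc1ccoc1 | intermediate
18 | [(2E)‑5‑(furan‑3‑yl)‑2‑methylpent‑2‑en‑1‑yl]barium chloride | Cl[Ba]C/C(C)=C/CCc1ccoc1 | intermediate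
19 | (5S)‑5‑[(2R,5R)‑5‑[(4E)‑7‑(furan‑3‑yl)‑2‑hydroxy‑4‑methylhept‑4‑en‑1‑yl]‑5‑methyloxolan‑2‑yl]‑5‑methyloxolan‑2‑one (epimers at the carbinol) | C/C(=C\CCc1ccoc1)CC(O)C[C@@]1(C)CC[C@H]([C@]2(C)CCC(=O)O2)O1 | intermediate
20 | (5S)‑5‑[(2R,5R)‑5‑[(4E)‑7‑(furan‑3‑yl)‑4‑methyl‑2‑oxohept‑4‑en‑1‑yl]‑5‑methyloxolan‑2‑yl]‑5‑methyloxolan‑2‑one | C/C(=C\CCc1ccoc1)CC(=O)C[C@@]1(C)CC[C@H]([C@]2(C)CCC(=O)O2)O1 | target

**Step count**
Total: 11 steps (the one‑flask operation of step 6 counted once). Longest linear sequence: 9 steps (1–7, 10, 11).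

**Three steps most likely to fail**

Step 6, the proposed new step. The iodane may instead oxidise and open the cyclopropanol. A 1,2‑acyl or methyl shift may outrun etherification at the hindered iodanyl carbon. The reagent may give poor face selection; its hand (either is available from methyl lactate) is chosen by trial, and the cis‑oxolane isomer is removed at 11. The fallback uses known chemistry, sets out from 9 and comes back at 10. Silylation of the primary hydroxyl (t‑BuMe2SiCl, imidazole) gives silyl ether F3. Shi epoxidation with the enantiomer of the D‑fructose‑derived ketone (made from L‑sorbose), Oxone (2KHSO5·KHSO4·K2SO4), K2CO3, MeCN/dimethoxymethane/water, 0 °C, gives epoxide F4. With BF3·OEt2 at −78 °C this undergoes the stereospecific anti semipinacol ring expansion to hydroxy cyclobutanone F5. Tf2O with 2,6‑di‑tert‑butyl‑4‑methylpyridine converts the secondary hydroxyl into triflate F6, which the tertiary hydroxyl displaces in the flask with inversion to give oxolane silyl ether F7. HF·pyridine then frees 10, which mCPBA oxidises to 11 as in step 6.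

Step 5, the Kulinkovich reaction on a conjugated ester that carries a free 1,3‑diol. The diolate can tie up titanium and the slow enoate can suffer simple Grignard addition. The fallback sets out from 8 and comes back at 9; it changes the substrate to one without free alkoxides. Me3SiCl and imidazole give bis(trimethylsilyl) ether F1. The same cyclopropanation then gives silylated cyclopropanol F2. Bu4NF buffered with AcOH returns 9.

Step 10, the allylbarium addition. Preparing activated barium is demanding, and α/γ or E/Z leakage and enolisation of the β‑alkoxy aldehyde are possible. The fallback sets out from 17 (with 12) and comes back at 20. PhSO2Na in DMF gives allyl sulfone F8. Lithiation (n‑BuLi, THF, −78 °C) and addition to 12 occur at the sulfone‑bearing carbon and give hydroxy sulfone F9. Dess–Martin oxidation gives keto sulfone F10. SmI2 in THF/MeOH at −78 °C removes the sulfone, and protonation of the enolate at the α‑carbon gives 20.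

**Further compounds**
F1 | step 5 | methyl (2E,6R)‑2,6‑dimethyl‑6,8‑bis[(trimethylsilyl)oxy]oct‑2‑enoate | COC(=O)/C(C)=C/CC[C@@](C)(O[Si](C)(C)C)CCO[Si](C)(C)C
F2 | step 5 | 1‑[(2E,6R)‑6‑methyl‑6,8‑bis[(trimethylsilyl)oxy]oct‑2‑en‑2‑yl]cyclopropan‑1‑ol | C[Si](C)(C)OCC[C@](C)(O[Si](C)(C)C)CC/C=C(\C)C1(O)CC1
F3 | step 6 | 1‑[(2E,6R)‑8‑{[tert‑butyl(dimethyl)silyl]oxy}‑6‑hydroxy‑6‑methyloct‑2‑en‑2‑yl]cyclopropan‑1‑ol | CC(C)(C)[Si](C)(C)OCC[C@](C)(O)CC/C=C(\C)C1(O)CC1
F4 | step 6 | 1‑[(2R,3S)‑3‑[(3R)‑5‑{[tert‑butyl(dimethyl)silyl]oxy}‑3‑hydroxy‑3‑methylpentyl]‑2‑methyloxiran‑2‑yl]cyclopropan‑1‑ol | CC(C)(C)[Si](C)(C)OCC[C@](C)(O)CC[C@@H]1O[C@@]1(C)C1(O)CC1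
F5 | step 6 | (2S)‑2‑[(1S,4R)‑6‑{[tert‑butyl(dimethyl)silyl]oxy}‑1,4‑dihydroxy‑4‑methylhexyl]‑2‑methylcyclobutan‑1‑one | CC(C)(C)[Si](C)(C)OCC[C@](C)(O)CC[C@H](O)[C@]1(C)CCC1=O
F6 | step 6 | (1S,4R)‑6‑{[tert‑butyl(dimethyl)silyl]oxy}‑4‑hydroxy‑4‑methyl‑1‑[(1S)‑1‑methyl‑2‑oxocyclobutyl]hexyl trifluoromethanesulfonate | CC(C)(C)[Si](C)(C)OCC[C@](C)(O)CC[C@H](OS(=O)(=O)C(F)(F)F)[C@]1(C)CCC1=O
F7 | step 6 | (2S)‑2‑[(2R,5R)‑5‑(2‑{[tert‑butyl(dimethyl)silyl]oxy}ethyl)‑5‑methyloxolan‑2‑yl]‑2‑methylcyclobutan‑1‑one | CC(C)(C)[Si](C)(C)OCC[C@@]1(C)CC[C@H]([C@]2(C)CCC2=O)O1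
F8 | step 10 | 3‑[(3E)‑4‑methyl‑5‑(phenylsulfonyl)pent‑3‑en‑1‑yl]furan | O=S(=O)(C/C(C)=C/CCc1ccoc1)c1ccccc1
F9 | step 10 | (5S)‑5‑[(2R,5R)‑5‑[(4E)‑7‑(furan‑3‑yl)‑2‑hydroxy‑4‑methyl‑3‑(phenylsulfonyl)hept‑4‑en‑1‑yl]‑5‑methyloxolan‑2‑yl]‑5‑methyloxolan‑2‑one (diastereomer mixture) | C/C(=C\CCc1ccoc1)C(C(O)C[C@@]1(C)CC[C@H]([C@]2(C)CCC(=O)O2)O1)S(=O)(=O)c1ccccc1
F10 | step 10 | (5S)‑5‑[(2R,5R)‑5‑[(4E)‑7‑(furan‑3‑yl)‑4‑methyl‑2‑oxo‑3‑(phenylsulfonyl)hept‑4‑en‑1‑yl]‑5‑methyloxolan‑2‑yl]‑5‑methyloxolan‑2‑one (diastereomer mixture) | C/C(=C\CCc1ccoc1)C(C(=O)C[C@@]1(C)CC[C@H]([C@]2(C)CCC(=O)O2)O1)S(=O)(=O)c1ccccc1
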